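A direct plan would close ring C last through the O1–C2 bond. Friedel–Crafts prenylation of 2,4-dihydroxybenzaldehyde A1 would give the 5-prenyl aldehyde A2, an enal would fuse ring D on to give chromene aldehyde A3, and A3 would be condensed with 4,5,7-trihydroxycoumarin A4. One cinchona thiourea would carry condensation, translactonisation and oxa-Michael closure to keto lactone A5, which would be hydrolysed to keto acid A6 and decarboxylated. Its weakest steps would be:
- the Friedel–Crafts prenylation, because C3, C5 and oxygen would compete and the wanted isomer would be a minor product;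
- the one-pot cascade, because C2 would be set by a reversible oxa-Michael addition flanked by free hydroxyls, so the ee could drift;
- the final decarboxylation, because ring C of A6 could open and C2 would racemise.

The route rests on the C2–C1' bond between ring C and ring B. Cutting there leaves a flat, achiral 5,7-dioxygenated chromone and a ring B arylboronic acid; one rhodium-catalysed asymmetric 1,4-arylation joins them and sets C2, the only stereocentre, irreversibly and without free base. The step exploits that C1' has one ortho substituent only (O2'; C6' bears hydrogen) and that O2' directs lithiation to C1'. Ring B is assembled regiospecifically on a resorcylate template: chelation places ring D at C3'/O4', and a para-Claisen–Cope shift moves a prenyl group from O2' to C5'. Friedel–Crafts prenylation, oxa-Michael closure of ring C and decarboxylation beside C2 have no counterpart.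

Key step: step 8

Assumption: 5,7-dihydroxy-4H-chromen-4-one is treated as a purchasable compound, and the (S,S) descriptor of the diene in step 8 (assigned by analogy with cyclohex-2-enone) stands for the enantiomer that delivers the aryl group to the Re face of C2.

**Step 1**
Reactants: 1 methyl 2,4-dihydroxybenzoate; 2 3-methylbut-2-enal
Product: 4 methyl 5-hydroxy-2,2-dimethyl-2H-chromene-6-carboxylate, via ortho-quinone methide 3 (not isolated)
Conditions: (H3NCH2CH2NH3)(OAc)2 (ethylenediammonium diacetate, 10 mol%), xylene, 140 °C, 12 h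
Reagents that add atoms: 3-methylbut-2-enal (compound 2), CC(C)=CC=O
Why: Formal [3+3] chromene annulation (Knoevenagel-type aldol, dehydration, oxa-6π electrocyclisation), in which the 2-OH stays hydrogen-bonded to the ester, so condensation should occur at C3 between the two oxygens and 3 should close through the free 4-oxygen to the angular 5-hydroxy-6-carboxylate; no stereocentre.

**Step 2**
Reactants: 4 methyl 5-hydroxy-2,2-dimethyl-2H-chromene-6-carboxylate; 5 1-bromo-3-methylbut-2-ene
Product: 6 methyl 2,2-dimethyl-5-[(3-methylbut-2-en-1-yl)oxy]-2H-chromene-6-carboxylate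
Conditions: K2CO3 (2 equiv), DMF, 50 °C, 12 h
Reagents that add atoms: 1-bromo-3-methylbut-2-ene (compound 5), CC(C)=CCBr
Why: Williamson ether synthesis on the only phenol, where carbonate in DMF is enough to alkylate the chelated hydroxyl with the primary allylic bromide by SN2.

**Step 3**
Reactants: 6 methyl 2,2-dimethyl-5-[(3-methylbut-2-en-1-yl)oxy]-2H-chromene-6-carboxylate
Product: 9 methyl 5-hydroxy-2,2-dimethyl-8-(3-methylbut-2-en-1-yl)-2H-chromene-6-carboxylate, via ortho dienone 7 (not isolated), via para dienone 8 (not isolated)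
Conditions: N,N-diethylaniline, 200 °C (sealed tube), 4 h, Ar
Reagents that add atoms: none
Why: para-Claisen–Cope rearrangement, in which the [3,3] shift of the prenyl ether can only reach a carbon-substituted ortho position (C6 or C4a), the non-enolisable dienone 7 passes the allyl unit on by a second [3,3] shift to C8 (para to the oxygen) with the normal prenyl terminus restored, and 8 tautomerises to the phenol; no stereocentre survives.

**Step 4**
Reactants: 9 methyl 5-hydroxy-2,2-dimethyl-8-(3-methylbut-2-en-1-yl)-2H-chromene-6-carboxylate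
Product: 11 2,2-dimethyl-8-(3-methylbut-2-en-1-yl)-2H-chromen-5-ol, via salicylic acid 10 (not isolated)
Conditions: NaOH (2 M aq)/MeOH 1:2, 70 °C, 8 h; then AcOH to pH 5, solvent exchange to DMF, 110 °C, 2 h, N2
Reagents that add atoms: none
Why: Ester saponification followed by thermal protodecarboxylation of the electron-rich salicylic acid (ipso-protonation at C6, ortho to the phenol and para to the pyran oxygen, then loss of CO2, as with resorcylic acids and 5-hydroxychromene-6-carboxylic acids of the cannabinoid acid type); base is used only at 70 °C so that the prenyl double bond should not move into conjugation.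

**Step 5**
Reactants: 11 2,2-dimethyl-8-(3-methylbut-2-en-1-yl)-2H-chromen-5-ol
Product: 12 5-(methoxymethoxy)-2,2-dimethyl-8-(3-methylbut-2-en-1-yl)-2H-chromene
Conditions: MOMCl (1.5 equiv), iPr2NEt (2 equiv), CH2Cl2, 0 °C to rt
Reagents that add atoms: chloromethyl methyl ether, COCCl
Why: Standard O-alkylation of a phenol with an α-chloro ether; the acetal serves as protecting group for O2' and as directing group for the next step.

**Step 6**
Reactants: 12 5-(methoxymethoxy)-2,2-dimethyl-8-(3-methylbut-2-en-1-yl)-2H-chromene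
Product: 15 [5-(methoxymethoxy)-2,2-dimethyl-8-(3-methylbut-2-en-1-yl)-2H-chromen-6-yl]boronic acid, via aryllithium 13 (not isolated), via lithium triisopropoxyborate 14 (not isolated)
Conditions: n-BuLi (1.2 equiv), TMEDA (1.2 equiv), THF, −20 to 0 °C, 1 h; B(OiPr)3 (2 equiv), −78 °C to rt; AcOH (1.2 equiv), H2O, 0 °C
Reagents that add atoms: triisopropyl borate, CC(C)OB(OC(C)C)OC(C)C; water, O
Why: Directed ortho-metalation, in which the acetal oxygens hold the base next to C6, the only ortho position that bears hydrogen (C4a is ring-fused), and borate trapping with mild hydrolysis gives the boronic acid; low temperature and short time should limit deprotonation of the benzylic-allylic CH2 of the prenyl group.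

**Step 7**
Reactants: 16 5,7-dihydroxy-4H-chromen-4-one
Product: 17 5,7-bis(methoxymethoxy)-4H-chromen-4-one
Conditions: NaH (2.4 equiv), MOMCl (2.4 equiv), DMF, 0 °C to rt
Reagents that add atoms: chloromethyl methyl ether, COCCl
Why: Double O-alkylation with the α-chloro ether, where NaH is needed for the hydrogen-bonded 5-OH; capping both phenols removes acidic protons and the 5-hydroxy-4-keto chelating site before the rhodium step.

**Step 8 (key step)**
Reactants: 15 [5-(methoxymethoxy)-2,2-dimethyl-8-(3-methylbut-2-en-1-yl)-2H-chromen-6-yl]boronic acid (2.5 equiv, in three portions); 17 5,7-bis(methoxymethoxy)-4H-chromen-4-one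
Product: 18 (2S)-5,7-bis(methoxymethoxy)-2-[5-(methoxymethoxy)-2,2-dimethyl-8-(3-methylbut-2-en-1-yl)-2H-chromen-6-yl]-2,3-dihydro-4H-chromen-4-one
Conditions: [RhCl(C2H4)2]2 (2.5 mol%), (S,S)-2,5-diphenylbicyclo[2.2.2]octa-2,5-diene (C20H18, 5.5 mol%), KOH (5 mol%, one per rhodium), degassed 1,4-dioxane/H2O 10:1, 30 °C, 24 h, Ar
Reagents that add atoms: none
Why: Rhodium-catalysed asymmetric 1,4-addition of an arylboronic acid to an enone (Hayashi–Miyaura reaction), a known reaction of chromones: the hydroxo-rhodium diene complex takes the aryl group from boron, the chromone C2=C3 bond coordinates and inserts into the aryl–rhodium bond so that the aryl group ends on C2 and rhodium on C3 as an oxa-π-allyl species, and water protonates this enolate to release 18 and regenerate the hydroxo complex. No ring is closed: preformed ring C and ring B are joined through the C2–C1' bond. C2, the only stereocentre, is set under catalyst control, because the two phenyl groups of the twofold-symmetric diene block one face of the bound chromone and the aryl group should migrate to the Re face of C2 (priorities O1 > C3 > H), which is 2S. The step needs 1,4- over 1,2-addition, which is inherent to insertion into an aryl–rhodium bond, and insertion faster than protodeboronation, which the single ortho substituent at C1' (C6' bears hydrogen), the excess of 15 and the low temperature should secure. It also needs the product not to ring-open to a chalcone, which the absence of free base (KOH only converts the chloride into the hydroxo complex) and the capped 5- and 7-oxygens should secure. The prenyl and chromene double bonds are unactivated and should not compete with the enone for the aryl–rhodium species.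

**Step 9**
Reactants: 18 (2S)-5,7-bis(methoxymethoxy)-2-[5-(methoxymethoxy)-2,2-dimethyl-8-(3-methylbut-2-en-1-yl)-2H-chromen-6-yl]-2,3-dihydro-4H-chromen-4-one
Product: 19 target
Conditions: HCl (3 M aq)/MeOH 1:5, 40 °C, 4 h, N2
Reagents that add atoms: none
Why: Acid-catalysed acetal cleavage (transacetalisation of the three aryl methoxymethyl ethers to methanol); no bond at C2 is touched, base is avoided because it would open ring C by retro-oxa-Michael reaction, and dilute acid at 40 °C should leave the prenyl and chromene double bonds alone.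

**Compound list**
1 | methyl 2,4-dihydroxybenzoate | COC(=O)c1ccc(O)cc1O | starting material
2 | 3-methylbut-2-enal | CC(C)=CC=O | starting material
3 | methyl 2-hydroxy-3-(3-methylbut-2-en-1-ylidene)-4-oxocyclohexa-1,5-diene-1-carboxylate (not isolated) | COC(=O)C1=C(O)C(=CC=C(C)C)C(=O)C=C1 | intermediate
4 | methyl 5-hydroxy-2,2-dimethyl-2H-chromene-6-carboxylate | COC(=O)c1ccc2OC(C)(C)C=Cc2c1O | intermediate
5 | 1-bromo-3-methylbut-2-ene | CC(C)=CCBr | starting material
6 | methyl 2,2-dimethyl-5-[(3-methylbut-2-en-1-yl)oxy]-2H-chromene-6-carboxylate | COC(=O)c1ccc2OC(C)(C)C=Cc2c1OCC=C(C)C | intermediate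
7 | methyl 2,2-dimethyl-6-(2-methylbut-3-en-2-yl)-5-oxo-5,6-dihydro-2H-chromene-6-carboxylate, racemic (not isolated) | COC(=O)C1(C(C)(C)C=C)C=CC2=C(C=CC(C)(C)O2)C1=O | intermediate
8 | methyl 2,2-dimethyl-8-(3-methylbut-2-en-1-yl)-5-oxo-5,8-dihydro-2H-chromene-6-carboxylate, racemic (not isolated) | COC(=O)C1=CC(CC=C(C)C)C2=C(C=CC(C)(C)O2)C1=O | intermediate
9 | methyl 5-hydroxy-2,2-dimethyl-8-(3-methylbut-2-en-1-yl)-2H-chromene-6-carboxylate | COC(=O)c1cc(CC=C(C)C)c2OC(C)(C)C=Cc2c1O | intermediate
10 | 5-hydroxy-2,2-dimethyl-8-(3-methylbut-2-en-1-yl)-2H-chromene-6-carboxylic acid (not isolated) | OC(=O)c1cc(CC=C(C)C)c2OC(C)(C)C=Cc2c1O | intermediate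
11 | 2,2-dimethyl-8-(3-methylbut-2-en-1-yl)-2H-chromen-5-ol | CC(C)=CCc1ccc(O)c2C=CC(C)(C)Oc12 | intermediate
12 | 5-(methoxymethoxy)-2,2-dimethyl-8-(3-methylbut-2-en-1-yl)-2H-chromene | COCOc1ccc(CC=C(C)C)c2OC(C)(C)C=Cc12 | intermediate
13 | [5-(methoxymethoxy)-2,2-dimethyl-8-(3-methylbut-2-en-1-yl)-2H-chromen-6-yl]lithium (not isolated) | [Li]c1cc(CC=C(C)C)c2OC(C)(C)C=Cc2c1OCOC | intermediate
14 | lithium triisopropoxy[5-(methoxymethoxy)-2,2-dimethyl-8-(3-methylbut-2-en-1-yl)-2H-chromen-6-yl]borate (not isolated) | [Li+].CC(C)O[B-](OC(C)C)(OC(C)C)c1cc(CC=C(C)C)c2OC(C)(C)C=Cc2c1OCOC | intermediate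
15 | [5-(methoxymethoxy)-2,2-dimethyl-8-(3-methylbut-2-en-1-yl)-2H-chromen-6-yl]boronic acid | COCOc1c(B(O)O)cc(CC=C(C)C)c2OC(C)(C)C=Cc12 | intermediate
16 | 5,7-dihydroxy-4H-chromen-4-one | O=c1ccoc2cc(O)cc(O)c12 | starting material
17 | 5,7-bis(methoxymethoxy)-4H-chromen-4-one | O=c1ccoc2cc(OCOC)cc(OCOC)c12 | intermediate
18 | (2S)-5,7-bis(methoxymethoxy)-2-[5-(methoxymethoxy)-2,2-dimethyl-8-(3-methylbut-2-en-1-yl)-2H-chromen-6-yl]-2,3-dihydro-4H-chromen-4-one | CC(C)=CCc1cc([C@@H]2CC(=O)c3c(OCOC)cc(OCOC)cc3O2)c(OCOC)c2c1OC(C)(C)C=C2 | intermediate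
19 | (2S)-5,7-dihydroxy-2-[5-hydroxy-2,2-dimethyl-8-(3-methylbut-2-en-1-yl)-2H-chromen-6-yl]-2,3-dihydro-4H-chromen-4-one | CC(C)=CCc1cc([C@@H]2CC(=O)c3c(O)cc(O)cc3O2)c(O)c2c1OC(C)(C)C=C2 | target

Total step count: 9. Longest linear sequence: 8 steps (steps 1 to 6, then 8 and 9); step 7 is a one-step side branch.

**Steps most likely to fail**

Step 8. The aryl–rhodium species from the electron-rich ortho-alkoxy boronic acid may be protonated faster than it inserts into the electron-rich chromone, or the diene may discriminate the two faces of C2 poorly with this hindered aryl group. The fallback sets out from 15 and 17. The addition would be run without asymmetric induction with the more active achiral complex [Rh(OH)(C8H12)]2 (C8H12 = cycloocta-1,5-diene; dioxane/H2O, 50 °C) to give the racemic tris(methoxymethyl) flavanone F1. The stereocentre would then be secured by kinetic resolution through asymmetric transfer hydrogenation with (C5Me5)RhCl[(R,R)-TsNCH(Ph)CH(Ph)NH2] (taken as the enantiomer that reduces the 2R ketone faster), HCO2H/Et3N 5:2, EtOAc, rt, stopped near half conversion. The 2R enantiomer would be reduced to the cis flavan-4-ol F2 and removed on silica; the unreacted 2S ketone is 18, where the route is rejoined.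

Step 6. n-BuLi may deprotonate the benzylic-allylic CH2 of the prenyl group in competition with C6, or the electron-rich boronic acid may lose boron during work-up. The fallback sets out from 11. Iodination with N-iodosuccinimide (CH2Cl2, −40 °C) should go to C6, the only ring carbon activated by both oxygens, and give 6-iodo-2,2-dimethyl-8-(3-methylbut-2-en-1-yl)-2H-chromen-5-ol F3. Methoxymethylation as in step 5 would give the iodo acetal F4. Iodine–magnesium exchange (i-PrMgCl·LiCl, THF, −20 °C) would give the arylmagnesium chloride F5 without any C–H deprotonation, and B(OiPr)3 followed by AcOH/H2O would return the route to 15.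

Step 9. Acid may ionise the C2–O1 bond (the benzylic cation is stabilised by O2' and O4'), which would racemise C2, or methanol may add to the chromene double bond. The fallback sets out from 11 and 16 and replaces all three methoxymethyl groups by 1-ethoxyethyl acetals, which are cleaved by a pyridinium salt at room temperature. Phenol 11 with ethyl vinyl ether (pyridinium p-toluenesulfonate cat., CH2Cl2) would give 5-(1-ethoxyethoxy)-2,2-dimethyl-8-(3-methylbut-2-en-1-yl)-2H-chromene F6. Lithiation and borylation as in step 6 would give the boronic acid F7. Chromone 16 with 1-chloroethyl ethyl ether (NaH, DMF) would give 5,7-bis(1-ethoxyethoxy)-4H-chromen-4-one F8. The addition of step 8 would give the (2S) tris(1-ethoxyethyl) flavanone F9 (a mixture of acetal epimers, which is irrelevant), and pyridinium p-toluenesulfonate (MeOH, rt) would release 19.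

**Further compounds**
F1 | step 8 | racemic 5,7-bis(methoxymethoxy)-2-[5-(methoxymethoxy)-2,2-dimethyl-8-(3-methylbut-2-en-1-yl)-2H-chromen-6-yl]-2,3-dihydro-4H-chromen-4-one | CC(C)=CCc1cc(C2CC(=O)c3c(OCOC)cc(OCOC)cc3O2)c(OCOC)c2c1OC(C)(C)C=C2
F2 | step 8 | (2R,4R)-5,7-bis(methoxymethoxy)-2-[5-(methoxymethoxy)-2,2-dimethyl-8-(3-methylbut-2-en-1-yl)-2H-chromen-6-yl]-3,4-dihydro-2H-chromen-4-ol (cis) | CC(C)=CCc1cc([C@H]2C[C@@H](O)c3c(OCOC)cc(OCOC)cc3O2)c(OCOC)c2c1OC(C)(C)C=C2
F3 | step 6 | 6-iodo-2,2-dimethyl-8-(3-methylbut-2-en-1-yl)-2H-chromen-5-ol | CC(C)=CCc1cc(I)c(O)c2C=CC(C)(C)Oc12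
F4 | step 6 | 6-iodo-5-(methoxymethoxy)-2,2-dimethyl-8-(3-methylbut-2-en-1-yl)-2H-chromene | COCOc1c(I)cc(CC=C(C)C)c2OC(C)(C)C=Cc12
F5 | step 6 | [5-(methoxymethoxy)-2,2-dimethyl-8-(3-methylbut-2-en-1-yl)-2H-chromen-6-yl]magnesium chloride | COCOc1c([Mg]Cl)cc(CC=C(C)C)c2OC(C)(C)C=Cc12
F6 | step 9 | 5-(1-ethoxyethoxy)-2,2-dimethyl-8-(3-methylbut-2-en-1-yl)-2H-chromene | CCOC(C)Oc1ccc(CC=C(C)C)c2OC(C)(C)C=Cc12
F7 | step 9 | [5-(1-ethoxyethoxy)-2,2-dimethyl-8-(3-methylbut-2-en-1-yl)-2H-chromen-6-yl]boronic acid | CCOC(C)Oc1c(B(O)O)cc(CC=C(C)C)c2OC(C)(C)C=Cc12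
F8 | step 9 | 5,7-bis(1-ethoxyethoxy)-4H-chromen-4-one | O=c1ccoc2cc(OC(C)OCC)cc(OC(C)OCC)c12
F9 | step 9 | (2S)-5,7-bis(1-ethoxyethoxy)-2-[5-(1-ethoxyethoxy)-2,2-dimethyl-8-(3-methylbut-2-en-1-yl)-2H-chromen-6-yl]-2,3-dihydro-4H-chromen-4-one | CC(C)=CCc1cc([C@@H]2CC(=O)c3c(OC(C)OCC)cc(OC(C)OCC)cc3O2)c(OC(C)OCC)c2c1OC(C)(C)C=C2
A1 | direct plan | 2,4-dihydroxybenzaldehyde | O=Cc1ccc(O)cc1O
A2 | direct plan | 2,4-dihydroxy-5-(3-methylbut-2-en-1-yl)benzaldehyde | CC(C)=CCc1cc(C=O)c(O)cc1O
A3 | direct plan | 5-hydroxy-2,2-dimethyl-8-(3-methylbut-2-en-1-yl)-2H-chromene-6-carbaldehyde | CC(C)=CCc1cc(C=O)c(O)c2c1OC(C)(C)C=C2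
A4 | direct plan | 4,5,7-trihydroxy-2H-chromen-2-one | O=C1C=C(O)c2c(O)cc(O)cc2O1
A5 | direct plan | (2S,3S)-cis keto lactone, the 3-carboxyflavanone lactonised onto the 2'-oxygen | CC(C)=CCc1cc2c(OC(=O)[C@H]3[C@@H]2Oc2cc(O)cc(O)c2C3=O)c2c1OC(C)(C)C=C2
A6 | direct plan | (2S)-5,7-dihydroxy-2-[5-hydroxy-2,2-dimethyl-8-(3-methylbut-2-en-1-yl)-2H-chromen-6-yl]-4-oxochromane-3-carboxylic acid, C3 labile | CC(C)=CCc1cc([C@@H]2C(C(=O)O)C(=O)c3c(O)cc(O)cc3O2)c(O)c2c1OC(C)(C)C=C2
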